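**Assumption:** Altisin (5-hydroxy-7,8,2′,6′-tetramethoxyflavone) has no stereocenters, so "single enantiomer" is vacuous and no stereochemistry needs to be set or protected.

## Retrosynthesis (overview)
1. The target comes from chelation-selective 5-O-demethylation of 5,7,8,2′,6′-pentamethoxyflavone.
2. The pyranone ring is closed by 6-endo-dig oxa-Michael addition of an o-hydroxyaryl ynone. This avoids the chalcone and Baker–Venkataraman routes.
3. The o-hydroxyaryl ynone comes from BCl3 demethylation of the one ortho OMe that is flanked by the acyl group and the 3-OMe, in a 2,3,4,6-tetramethoxyphenyl ynone.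
4. That ynone is made by adding the aryllithium from 1,2,3,5-tetramethoxybenzene (a symmetric arene, so only one lithiation site) to an alkynyl Weinreb amide derived from 2,6-dimethoxyphenylacetylene.
5. Rings A and B are present from the start; ring C is formed in Step 6.

## Route

**Step 1**
Reactants: 1 (3,4,5-trimethoxyphenol)
Product: 2 (1,2,3,5-tetramethoxybenzene)
Conditions: MeI, K2CO3, acetone, reflux
Reagents that add atoms: MeI, CI
Why: Williamson O-methylation of the phenol gives a C2-symmetric tetramethoxyarene, so the next lithiation has only one possible site.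

**Step 2**
Reactants: 3 (2,6-dimethoxybenzaldehyde)
Product: 4 (1-ethynyl-2,6-dimethoxybenzene)
Conditions: Bestmann–Ohira reagent, K2CO3, MeOH, 0 °C → rt
Reagents that add atoms: dimethyl (1-diazo-2-oxopropyl)phosphonate, COP(=O)(OC)C(=[N+]=[N-])C(C)=O (supplies the alkyne terminal carbon)
Why: Seyferth–Gilbert homologation under Ohira–Bestmann conditions converts the aldehyde to the terminal alkyne and tolerates the hindered, electron-rich aldehyde.

**Step 3**
Reactants: 4 (1-ethynyl-2,6-dimethoxybenzene); 5 (N-methoxy-N-methylcarbamoyl chloride)
Product: 6 (3-(2,6-dimethoxyphenyl)-N-methoxy-N-methylprop-2-ynamide)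
Conditions: n-BuLi, THF, −78 °C; then 5, −78 °C → 0 °C
Reagents that add atoms: none beyond numbered 5 (n-BuLi only deprotonates)
Why: The lithium acetylide undergoes acylation at the carbamoyl chloride, a standard route to alkynyl Weinreb amides.

**Step 4**
Reactants: 2 (1,2,3,5-tetramethoxybenzene); 6 (alkynyl Weinreb amide)
Product: 7 (1-(2,3,4,6-tetramethoxyphenyl)-3-(2,6-dimethoxyphenyl)prop-2-yn-1-one)
Conditions: n-BuLi (1.05 equiv), THF, 0 °C → rt, 1.5 h; cool to −78 °C, add 6, then quench with sat. NH4Cl at −78 °C
Reagents that add atoms: none beyond numbered 6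
Why: Directed ortho-metalation occurs at the CH flanked by two OMe groups, which is the only kind of CH available by symmetry. The aryllithium adds 1,2 to the Weinreb amide, and the stable chelated tetrahedral intermediate prevents over-addition, giving the ynone on workup.

**Step 5**
Reactants: 7 (ynone)
Product: 8 (1-(2-hydroxy-3,4,6-trimethoxyphenyl)-3-(2,6-dimethoxyphenyl)prop-2-yn-1-one)
Conditions: BCl3 (1.1 equiv), CH2Cl2, −78 → 0 °C, 1 h; aq. NaHCO3 workup
Reagents that add atoms: none (Me is lost as MeCl; no Cl is retained)
Why: Proposed new method: BCl3 chelates the ketone and cleaves an ortho methyl ether, as in the known ortho-demethylation of o-methoxyaryl ketones. I expect the buttressed C2-OMe, which is flanked by the acyl group and the 3-OMe, to be cleaved preferentially because this relieves steric strain. Limiting BCl3 to about one equivalent prevents double demethylation. If chloride adds to the ynone, the resulting β-chlorovinyl ketone still closes to the same flavone in Step 6 by addition–elimination.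

**Step 6**
Reactants: 8 (o-hydroxyaryl ynone)
Product: 9 (5,7,8,2′,6′-pentamethoxyflavone)
Conditions: K2CO3, acetone, reflux
Reagents that add atoms: none
Why: The phenoxide adds to the β-carbon of the ynone in a 6-endo-dig oxa-Michael reaction, followed by protonation, which forms the flavone C ring. O1 is fixed by the phenol position set in Step 5.

**Step 7**
Reactants: 9 (pentamethoxyflavone)
Product: 10 (Altisin)
Conditions: BCl3 (1.2 equiv), CH2Cl2, −78 → 0 °C; aq. workup
Reagents that add atoms: none
Why: Chelation-controlled regioselective cleavage of the peri 5-OMe, which is hydrogen-bond-like bound to the C4 carbonyl through boron, is well known for polymethoxyflavones. The 8-OMe and the 2′,6′-OMe groups have no such chelation and survive.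

## Checks
- **Target match:** Compound 10 has the C2 aryl group (2,6-dimethoxyphenyl), C4=O, 5-OH, 6-H, 7-OMe, 8-OMe and O1. This matches the target SMILES.
- **Atom bookkeeping:** 7 is C21H22O7. Steps 5 and 6 lose CH2 and then isomerize (C20H20O7). Step 7 loses another CH2, giving C19H18O7.
- **Functional-group survival:** The ynone is formed only at −78 °C and quenched cold. BCl3 is limited to about one equivalent in Step 5, so the aryl methyl ethers other than the targeted ortho OMe survive. The C2=C3 bond is untouched in Step 7.
- **Stereochemistry:** None is required.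

## Compound list
1 | 3,4,5-trimethoxyphenol | COc1cc(O)cc(OC)c1OC | starting material
2 | 1,2,3,5-tetramethoxybenzene | COc1cc(OC)c(OC)c(OC)c1 | intermediate
3 | 2,6-dimethoxybenzaldehyde | COc1cccc(OC)c1C=O | starting material
4 | 1-ethynyl-2,6-dimethoxybenzene | COc1cccc(OC)c1C#C | intermediate
5 | N-methoxy-N-methylcarbamoyl chloride | CON(C)C(=O)Cl | starting material
6 | 3-(2,6-dimethoxyphenyl)-N-methoxy-N-methylprop-2-ynamide | CON(C)C(=O)C#Cc1c(OC)cccc1OC | intermediate
7 | 1-(2,3,4,6-tetramethoxyphenyl)-3-(2,6-dimethoxyphenyl)prop-2-yn-1-one | COc1cc(OC)c(C(=O)C#Cc2c(OC)cccc2OC)c(OC)c1OC | intermediate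
8 | 1-(2-hydroxy-3,4,6-trimethoxyphenyl)-3-(2,6-dimethoxyphenyl)prop-2-yn-1-one | COc1cc(OC)c(C(=O)C#Cc2c(OC)cccc2OC)c(O)c1OC | intermediate
9 | 5,7,8,2′,6′-pentamethoxyflavone | COc1cccc(OC)c1-c1cc(=O)c2c(OC)cc(OC)c(OC)c2o1 | intermediate
10 | Altisin (5-hydroxy-7,8,2′,6′-tetramethoxyflavone; achiral) | COc1cccc(OC)c1-c1cc(=O)c2c(O)cc(OC)c(OC)c2o1 | target

## Totals
- Total steps: 7.
- Longest linear sequence: 6 steps (3 → 4 → 6 → 7 → 8 → 9 → 10).

## Three steps most likely to fail, with fallbacks
1. **Step 5 (regioselective mono-demethylation in the presence of the ynone).** The wrong ortho OMe could be cleaved, giving the 5,6,7-isomer after cyclization, or chloride could add to the ynone.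
   - Fallback: set O1 by construction. Make 2-hydroxy-3,4,6-trimethoxybenzaldehyde from commercial 2-hydroxy-4,6-dimethoxyacetophenone by Duff formylation at C3, Dakin oxidation, and selective 3-O-methylation. Then add the lithium acetylide of 4 to the aldehyde, oxidize with MnO2, and cyclize as in Step 6.
2. **Step 4 (hindered, di-ortho-substituted aryllithium adding to the alkynyl Weinreb amide).** Conjugate addition or low conversion is possible.
   - Fallback: iodinate 2 with NIS to give 1-iodo-2,3,4,6-tetramethoxybenzene. Then run a Pd-catalysed carbonylative Sonogashira coupling with 4 under CO to give ynone 7.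
3. **Step 7 (selective 5-demethylation).** Over-cleavage of the 8-OMe or the 2′,6′-OMe groups would give mixtures.
   - Fallback: carry the 5-oxygen as a MOM ether from the start, using a regio-defined A-ring aldehyde such as 2-hydroxy-3,4-dimethoxy-6-(methoxymethoxy)benzaldehyde. It is then unmasked with mild HCl/MeOH, so no Lewis-acid demethylation is needed.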